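The earlier runs and the new flask stem from a simulated flask from invented constants, and the scatter is random.

Time here is best counted in turnovers, not minutes, because the question is how far this flask gets.

- gamma: substrate 0.61 M; run made earlier
- flask: substrate 0.41 M; time 15 min

gamma run (percent of the substrate charged)

| time / s | isomer of the product / % | target / % | substrate / % |
|---|---|---|---|
| 10.0 | 0.8 | 1.8 | 98.4 |
| 20.0 | 0.2 | 1.5 | 97.7 |
| 30.0 | 1.0 | 2.9 | 95.5 |
| 50.0 | 1.6 | 4.0 | 93.7 |
| 60.0 | 1.9 | 5.0 | 90.9 |
| 90.0 | 1.3 | 6.2 | 88.9 |

(readings scatter by 0.5 percentage points)

1. ratio of isomer of the product to target at 15 s
2. ratio of isomer of the product to target at 15 min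

- the earlier runs were read with a standard deviation of 0.5 percentage points
- a reading or a percentage of target counts all its forms, free or not
- a reading of substrate is of its free form alone

Fit the gamma run through the origin. Target and isomer of the product together appear at a rate that, if first order in substrate, gives k = 0.0595 /min. The same fits, taken separately, give a split s (a selectivity factor), isomer made per target made, of 0.296. Now define the turnover count N as k times the elapsed time, so that the substrate left is exp(−N); for the whole flask run N = 0.892.

Watch the flask slowly. At 15 s, N is 0.0149 and my count leaves 98.5% of the substrate in this flask, so I expect the ratio to read s. But s is itself a reading: in the gamma run the isomer of the product read 0.8% at 10.0 s, with a scatter of 0.5 percentage points. At 7.50 min, N is 0.446 and my count leaves 64.0% of the substrate. The gamma readings at 90.0 s already fall 3.6 points short, and my count leaves that aside. At 15 min, I reckon 41.0% substrate, 45.5% target and 13.5% isomer. N counts how much substrate has been used, not what the steps from the products do to the ratio, so keeping the ratio at s here is my assumption and not a result of N.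

The forecast agrees, with 0.3 at 15 s and 0.3 at 15 min, holding that “A parallel ratio shouldn't depend on concentration if both paths have the same order”.

The flask gives 0.234 and 0.264.

    substrate ⇌ target (K = 3.10, k = 0.0470 /min)
    substrate ⇌ isomer of the product (K = 2.40, k = 0.0110 /min)
    target ⇌ isomer of the product (k = 0.00450 /min)
    substrate + target ⇌ idle adduct, settled at all times (K = 2.10 /M)
    substrate → decomposition product (k = 1.00 × 10⁻⁴ /min)

So the forecast stood 1.28 times too high at 15 s and within tolerance at 15 min. In this flask, 40% of the substrate is left unbound, against the 41.0% from N. N carries no concentration, so for the neighbouring flask, charged with 0.16 M of substrate, it stays 0.892 and again gives 41.0%. That flask holds 43% unbound, with idle adduct at 10.3% against 20.2% in this flask, and its ratio is 0.235 at 15 s and 0.275 at 15 min.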